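**Plan**

- Lignan locants: C7 (guaiacyl-bearing), C8, C9 (lactone C=O), C7′ (syringyl-bearing), C8′, C9′ (ether CH2). The core is a γ-lactone (C9–O–C7′) and a tetrahydrofuran (C7–O–C9′), cis-fused through C8–C8′.
- Enabling feature: each fusion carbon carries one aryl carbinol carbon (C7, C7′) and one oxidised one-carbon arm (C9, C9′), so C9–C8–C8′–C9′ maps onto the carbonyl/α/β/γ carbons of a 5-substituted butenolide.
- Retrosynthetic cuts, in order: the C7–O ether bond; C9′ back to a CH(OH)–CH2OH arm (one carbon excised); the lactone oxygen moved from C7′ back to C9′; then C8–C7 and C8′–C7′ together.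
- Forward: the butenolide ring passes through the three-component coupling as the C9 lactone, is re-hung on O7′ after ketone reduction, and the tetrahydrofuran closes last.
- Stereochemistry: C5 of the D-glutamate-derived (R)-butenolide sets C8′ and, through it, C8. C7′ comes from Felkin–Anh hydride delivery, and C7 from cationic closure on the convex face. The template centre leaves as achiral C9′H2.

Key step: step 8

Remark: O-benzylvanillin (12) is assumed to be purchased; carbinol C7 is carried as an epimer mixture until step 14.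

**Route**

Step 1
Reactants: 1 D-glutamic acid
Product: 2 (R)-5-oxotetrahydrofuran-2-carboxylic acid
Conditions: NaNO2, aq. HCl, 0 °C → rt
Reagents that add atoms: none
Why: Diazotisation with neighbouring-carboxylate participation (α-lactone, then attack by the γ-carboxylate) is the classical deaminative lactonisation and should give the γ-lactone acid with net retention by double inversion.

Step 2
Reactants: 2 (R)-5-oxotetrahydrofuran-2-carboxylic acid
Product: 3 (R)-5-(hydroxymethyl)dihydrofuran-2(3H)-one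
Conditions: BH3·SMe2, THF, 0 °C → rt; MeOH
Reagents that add atoms: none
Why: Chemoselective borane reduction takes the free carboxylic acid much faster than the lactone and does not touch the stereocentre.

Step 3
Reactants: 3 (R)-5-(hydroxymethyl)dihydrofuran-2(3H)-one
Product: 4 (R)-5-[(tert-butyldiphenylsilyloxy)methyl]dihydrofuran-2(3H)-one
Conditions: TBDPSCl, imidazole, DMF, 0 °C → rt
Reagents that add atoms: tert-butyl(chloro)diphenylsilane, CC(C)(C)[Si](Cl)(c1ccccc1)c1ccccc1
Why: Standard silylation of a primary alcohol; the bulky silyl ether shields one face of the later butenolide and is removed by fluoride, so the ionisable C7 benzylic carbinol never meets acid before the carbon excision.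

Step 4
Reactants: 4 (R)-5-[(tert-butyldiphenylsilyloxy)methyl]dihydrofuran-2(3H)-one
Product: 6 (5R)-5-[(tert-butyldiphenylsilyloxy)methyl]-3-(phenylselanyl)dihydrofuran-2(3H)-one (C3 epimers), via lithium enolate 5 (not isolated)
Conditions: LDA, THF, −78 °C; PhSeBr, −78 °C
Reagents that add atoms: phenylselenyl bromide, Br[Se]c1ccccc1
Why: α-Selenenylation of a lactone lithium enolate is routine, and C5 is not enolisable, so its configuration is kept.

Step 5
Reactants: 6 (5R)-5-[(tert-butyldiphenylsilyloxy)methyl]-3-(phenylselanyl)dihydrofuran-2(3H)-one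
Product: 8 (R)-5-[(tert-butyldiphenylsilyloxy)methyl]furan-2(5H)-one, via selenoxide 7 (not isolated)
Conditions: 30% H2O2, pyridine, CH2Cl2, 0 °C → rt
Reagents that add atoms: none
Why: Selenide oxidation followed by syn-selenoxide elimination toward C4–H should give the endocyclic butenolide below room temperature without disturbing C5.

Step 6
Reactants: 9 syringaldehyde
Product: 10 4-(benzyloxy)-3,5-dimethoxybenzaldehyde
Conditions: BnBr, K2CO3, DMF, 60 °C
Reagents that add atoms: benzyl bromide, BrCc1ccccc1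
Why: Williamson etherification of the phenol; the benzyl ether tolerates organolithium, Hg(II), hydride, periodate and mild acid.

Step 7
Reactants: 10 4-(benzyloxy)-3,5-dimethoxybenzaldehyde
Product: 11 2-[4-(benzyloxy)-3,5-dimethoxyphenyl]-1,3-dithiane
Conditions: HS(CH2)3SH, BF3·OEt2 (cat.), CH2Cl2, 0 °C → rt
Reagents that add atoms: propane-1,3-dithiol, SCCCS
Why: Lewis-acid-catalysed dithioacetalisation turns the aldehyde into an acyl-anion precursor (Corey–Seebach umpolung).

Step 8
Reactants: 11 2-[4-(benzyloxy)-3,5-dimethoxyphenyl]-1,3-dithiane; 8 (R)-5-[(tert-butyldiphenylsilyloxy)methyl]furan-2(5H)-one; 12 4-(benzyloxy)-3-methoxybenzaldehyde (O-benzylvanillin)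
Product: 15 (3S,4R,5R)-3-[(4-benzyloxy-3-methoxyphenyl)(hydroxy)methyl]-4-[2-(4-benzyloxy-3,5-dimethoxyphenyl)-1,3-dithian-2-yl]-5-[(tert-butyldiphenylsilyloxy)methyl]dihydrofuran-2(3H)-one (C7 carbinol epimers), via 2-lithio-1,3-dithiane 13 (not isolated), via lithium lactone enolate 14 (not isolated)
Conditions: n-BuLi, THF, −78 → −20 °C; 8, −78 °C; 12, −78 °C; AcOH, −78 °C
Reagents that add atoms: none
Why: Deprotonation of 11 gives the soft, sulfur- and aryl-stabilised carbanion 13, which adds 1,4 to butenolide 8 (Michael addition, C7′–C8′) and leaves lithium enolate 14; this is trapped in the same flask by aldehyde 12 in an aldol addition (C8–C7). The closest known reaction type is the tandem conjugate addition–aldol (or alkylation) of 2-aryl-2-lithio-1,3-dithianes on butenolides used for lactone lignans. No ring is formed; the butenolide ring is simply carried on as the C9 lactone. C8′ is set by the C5 silyloxymethyl group, which blocks its own face so that 13 enters anti; C8 is then set by the very bulky dithianyl group on C8′, the aldehyde approaching the enolate anti to it (trans,trans lactone); C7 is left uncontrolled because it is re-formed in step 14. The step needs 1,4- over 1,2-addition and addition over γ-deprotonation, which the delocalised, hindered anion in THF at −78 °C should secure, and it needs the aldolate to survive, which the cold acetic acid quench should secure.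

Step 9
Reactants: 15 dithiane aldol adduct
Product: 16 (3S,4R,5R)-4-[4-(benzyloxy)-3,5-dimethoxybenzoyl]-3-[(4-benzyloxy-3-methoxyphenyl)(hydroxy)methyl]-5-[(tert-butyldiphenylsilyloxy)methyl]dihydrofuran-2(3H)-one
Conditions: Hg(ClO4)2·3H2O, CaCO3, THF–H2O (5:1), 0 °C → rt
Reagents that add atoms: water, O
Why: Hg(II)-assisted dithioketal hydrolysis (thiophilic activation, water capture of the thionium ion) under carbonate buffering should unmask the aryl ketone while sparing the silyl ether, the aldol and the trans,trans lactone.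

Step 10
Reactants: 16 keto lactone
Product: 18 (3S,4R,5S)-5-[4-(benzyloxy)-3,5-dimethoxyphenyl]-3-[(4-benzyloxy-3-methoxyphenyl)(hydroxy)methyl]-4-[(1R)-2-(tert-butyldiphenylsilyloxy)-1-hydroxyethyl]dihydrofuran-2(3H)-one, via dilithium dialkoxide 17 (not isolated)
Conditions: L-Selectride (2.5 equiv), THF, −78 → −20 °C; AcOH
Reagents that add atoms: none
Why: Chemoselective ketone reduction by the bulky borohydride under Felkin–Anh control (hydride approaches C7′ anti to the more branched ring carbon C8, passing C8′–H) should set 7′S; on warming, the new lithium alkoxide acylates itself at C9 (translactonisation through a bicyclic tetrahedral intermediate, as known for β-aroyl-α-(hydroxybenzyl)butyrolactones), and the released C9′ alkoxide is stabilised by chelation to the neighbouring silyloxy oxygen.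

Step 11
Reactants: 18 translactonised silyl ether
Product: 19 (3S,4R,5S)-5-[4-(benzyloxy)-3,5-dimethoxyphenyl]-3-[(4-benzyloxy-3-methoxyphenyl)(hydroxy)methyl]-4-[(1R)-1,2-dihydroxyethyl]dihydrofuran-2(3H)-one
Conditions: HF·pyridine, pyridine, THF, 0 °C → rt
Reagents that add atoms: none
Why: Fluoride desilylation under buffered, non-basic conditions should free the 1,2-diol without acyl migration, retro-aldol or benzylic ionisation; any silyl group that migrated to O9′ in step 10 is removed here as well.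

Step 12
Reactants: 19 triol lactone
Product: 21 (3S,3aS,6aS)-6-(4-benzyloxy-3-methoxyphenyl)-3-(4-benzyloxy-3,5-dimethoxyphenyl)-4-hydroxytetrahydro-1H,3H-furo[3,4-c]furan-1-one (lactol; epimers at C4 and C6), via open-chain hydroxy aldehyde 20 (not isolated)
Conditions: NaIO4, THF–pH 7 phosphate buffer, 0 °C → rt
Reagents that add atoms: none
Why: Periodate glycol cleavage (Malaprade) removes the template carbon as formaldehyde, and the C9′ aldehyde should be captured at once by the cis-disposed C7 hydroxyl as a five-membered lactol, which protects C8′ from epimerisation.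

Step 13
Reactants: 21 bicyclic lactol
Product: 22 (3S,4R,5S)-5-[4-(benzyloxy)-3,5-dimethoxyphenyl]-3-[(4-benzyloxy-3-methoxyphenyl)(hydroxy)methyl]-4-(hydroxymethyl)dihydrofuran-2(3H)-one
Conditions: NaBH4, THF–MeOH, −20 → 0 °C; AcOH
Reagents that add atoms: none
Why: Borohydride reduces the lactol through its open aldehyde form while the γ-lactone is inert at low temperature (chemoselective aldehyde reduction), and the lactone should stay on O7′ because the isomeric lactone would trade a primary for a hindered benzylic alkoxide.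

Step 14
Reactants: 22 diol lactone
Product: 23 (3S,3aR,6S,6aS)-6-[4-(benzyloxy)-3-methoxyphenyl]-3-[4-(benzyloxy)-3,5-dimethoxyphenyl]tetrahydro-1H,3H-furo[3,4-c]furan-1-one
Conditions: CSA (cat.), 4 Å MS, CH2Cl2, rt
Reagents that add atoms: none
Why: Acid-catalysed SN1 cycloetherification: the p-alkoxybenzylic C7 carbinol ionises, the cis-placed C9′ hydroxyl closes the tetrahydrofuran, both C7 epimers converge, and the aryl group should settle on the convex face anti to the C9 carbonyl (7S); the twisted, less donating 4-alkoxy group of the syringyl ring and the poorer carboxylate leaving group should keep C7′ intact.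

Step 15
Reactants: 23 dibenzyl ether of the target
Product: 24 (3S,3aR,6S,6aS)-6-(4-hydroxy-3-methoxyphenyl)-3-(4-hydroxy-3,5-dimethoxyphenyl)tetrahydro-1H,3H-furo[3,4-c]furan-1-one (target)
Conditions: H2 (1 atm), 10% Pd/C, EtOAc, rt, stopped at full debenzylation
Reagents that add atoms: none
Why: Catalytic hydrogenolysis should cleave the two aryl benzyl ethers much faster than the ring benzylic ether and lactone C–O bonds in a neutral aprotic solvent.

**Compound list**

1 | D-glutamic acid | N[C@H](CCC(=O)O)C(=O)O | starting material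
2 | (R)-5-oxotetrahydrofuran-2-carboxylic acid | O=C1O[C@@H](C(=O)O)CC1 | intermediate
3 | (R)-5-(hydroxymethyl)dihydrofuran-2(3H)-one | O=C1O[C@@H](CO)CC1 | intermediate
4 | (R)-5-[(tert-butyldiphenylsilyloxy)methyl]dihydrofuran-2(3H)-one | O=C1O[C@@H](CO[Si](c2ccccc2)(c2ccccc2)C(C)(C)C)CC1 | intermediate
5 | lithium enolate of 4 | [Li+].[O-]C1=CC[C@H](CO[Si](c2ccccc2)(c2ccccc2)C(C)(C)C)O1 | intermediate
6 | (5R)-5-[(tert-butyldiphenylsilyloxy)methyl]-3-(phenylselanyl)dihydrofuran-2(3H)-one, C3 epimers | O=C1O[C@@H](CO[Si](c2ccccc2)(c2ccccc2)C(C)(C)C)CC1[Se]c1ccccc1 | intermediate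
7 | selenoxide of 6 | O=C1O[C@@H](CO[Si](c2ccccc2)(c2ccccc2)C(C)(C)C)CC1[Se](=O)c1ccccc1 | intermediate
8 | (R)-5-[(tert-butyldiphenylsilyloxy)methyl]furan-2(5H)-one | O=C1O[C@@H](CO[Si](c2ccccc2)(c2ccccc2)C(C)(C)C)C=C1 | intermediate
9 | syringaldehyde | COc1cc(C=O)cc(OC)c1O | starting material
10 | 4-(benzyloxy)-3,5-dimethoxybenzaldehyde | COc1cc(C=O)cc(OC)c1OCc1ccccc1 | intermediate
11 | 2-[4-(benzyloxy)-3,5-dimethoxyphenyl]-1,3-dithiane | COc1cc(C2SCCCS2)cc(OC)c1OCc1ccccc1 | intermediate
12 | 4-(benzyloxy)-3-methoxybenzaldehyde (O-benzylvanillin) | COc1cc(C=O)ccc1OCc1ccccc1 | starting material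
13 | 2-lithio derivative of 11 | [Li]C1(c2cc(OC)c(OCc3ccccc3)c(OC)c2)SCCCS1 | intermediate
14 | lithium enolate of the (4R,5R) Michael adduct | [Li+].[O-]C1=C[C@@H](C2(c3cc(OC)c(OCc4ccccc4)c(OC)c3)SCCCS2)[C@H](CO[Si](c2ccccc2)(c2ccccc2)C(C)(C)C)O1 | intermediate
15 | (3S,4R,5R)-3-[(4-benzyloxy-3-methoxyphenyl)(hydroxy)methyl]-4-[2-(4-benzyloxy-3,5-dimethoxyphenyl)-1,3-dithian-2-yl]-5-[(tert-butyldiphenylsilyloxy)methyl]dihydrofuran-2(3H)-one, carbinol epimers | O=C1O[C@@H](CO[Si](c2ccccc2)(c2ccccc2)C(C)(C)C)[C@H](C2(c3cc(OC)c(OCc4ccccc4)c(OC)c3)SCCCS2)[C@H]1C(O)c1ccc(OCc2ccccc2)c(OC)c1 | intermediate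
16 | (3S,4R,5R)-4-[4-(benzyloxy)-3,5-dimethoxybenzoyl]-3-[(4-benzyloxy-3-methoxyphenyl)(hydroxy)methyl]-5-[(tert-butyldiphenylsilyloxy)methyl]dihydrofuran-2(3H)-one | O=C1O[C@@H](CO[Si](c2ccccc2)(c2ccccc2)C(C)(C)C)[C@H](C(=O)c2cc(OC)c(OCc3ccccc3)c(OC)c2)[C@H]1C(O)c1ccc(OCc2ccccc2)c(OC)c1 | intermediate
17 | dilithium 7,7′-dialkoxide of the (7′S)-alcohol, lactone still on O9′ | [Li+].[Li+].O=C1O[C@@H](CO[Si](c2ccccc2)(c2ccccc2)C(C)(C)C)[C@H]([C@H]([O-])c2cc(OC)c(OCc3ccccc3)c(OC)c2)[C@H]1C([O-])c1ccc(OCc2ccccc2)c(OC)c1 | intermediate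
18 | (3S,4R,5S)-5-[4-(benzyloxy)-3,5-dimethoxyphenyl]-3-[(4-benzyloxy-3-methoxyphenyl)(hydroxy)methyl]-4-[(1R)-2-(tert-butyldiphenylsilyloxy)-1-hydroxyethyl]dihydrofuran-2(3H)-one | O=C1O[C@H](c2cc(OC)c(OCc3ccccc3)c(OC)c2)[C@@H]([C@@H](O)CO[Si](c2ccccc2)(c2ccccc2)C(C)(C)C)[C@H]1C(O)c1ccc(OCc2ccccc2)c(OC)c1 | intermediate
19 | (3S,4R,5S)-5-[4-(benzyloxy)-3,5-dimethoxyphenyl]-3-[(4-benzyloxy-3-methoxyphenyl)(hydroxy)methyl]-4-[(1R)-1,2-dihydroxyethyl]dihydrofuran-2(3H)-one | O=C1O[C@H](c2cc(OC)c(OCc3ccccc3)c(OC)c2)[C@@H]([C@@H](O)CO)[C@H]1C(O)c1ccc(OCc2ccccc2)c(OC)c1 | intermediate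
20 | open-chain hydroxy aldehyde (C9′ formyl on the O7′ lactone) | O=C1O[C@H](c2cc(OC)c(OCc3ccccc3)c(OC)c2)[C@@H](C=O)[C@H]1C(O)c1ccc(OCc2ccccc2)c(OC)c1 | intermediate
21 | (3S,3aS,6aS)-6-(4-benzyloxy-3-methoxyphenyl)-3-(4-benzyloxy-3,5-dimethoxyphenyl)-4-hydroxytetrahydro-1H,3H-furo[3,4-c]furan-1-one, lactol, epimers at C4 and C6 | COc1cc(C2OC(O)[C@H]3[C@@H]2C(=O)O[C@@H]3c2cc(OC)c(OCc4ccccc4)c(OC)c2)ccc1OCc1ccccc1 | intermediate
22 | (3S,4R,5S)-5-[4-(benzyloxy)-3,5-dimethoxyphenyl]-3-[(4-benzyloxy-3-methoxyphenyl)(hydroxy)methyl]-4-(hydroxymethyl)dihydrofuran-2(3H)-one | O=C1O[C@H](c2cc(OC)c(OCc3ccccc3)c(OC)c2)[C@@H](CO)[C@H]1C(O)c1ccc(OCc2ccccc2)c(OC)c1 | intermediate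
23 | (3S,3aR,6S,6aS)-6-[4-(benzyloxy)-3-methoxyphenyl]-3-[4-(benzyloxy)-3,5-dimethoxyphenyl]tetrahydro-1H,3H-furo[3,4-c]furan-1-one | COc1cc([C@H]2OC[C@H]3[C@@H]2C(=O)O[C@@H]3c2cc(OC)c(OCc4ccccc4)c(OC)c2)ccc1OCc1ccccc1 | intermediate
24 | (3S,3aR,6S,6aS)-6-(4-hydroxy-3-methoxyphenyl)-3-(4-hydroxy-3,5-dimethoxyphenyl)tetrahydro-1H,3H-furo[3,4-c]furan-1-one | COc1cc([C@H]2OC[C@H]3[C@@H]2C(=O)O[C@@H]3c2cc(OC)c(O)c(OC)c2)ccc1O | target

**Step count**

Total: 15 steps. Longest linear sequence: 13 steps (steps 1–5, then 8–15).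

**Steps most likely to fail**

1. Step 10. Hydride delivery may discriminate poorly between the two faces of the ketone, because the silyloxymethyl-bearing ring carbon competes with C8 as the large α-substituent. The acyl shift to O7′ may also stall at an equilibrium mixture. Fallback, setting out from 16: a catalyst-controlled Corey–Bakshi–Shibata reduction ((R)-Me-CBS, BH3·SMe2, THF, −20 °C) should give the untransposed (7′S)-hydroxy lactone F2 under non-alkoxide conditions. HF·pyridine then gives the triol lactone F3. LiOH (THF–H2O, 0 °C) opens the lactone to the lithium carboxylate F4, whose free C9′/CH2OH glycol is cleaved with NaIO4 at pH 7. Acidification with dilute HCl to pH 3 lets the acid close on O7′, the only γ-hydroxyl left, while the aldehyde is held as the C7–O lactol. The route is rejoined at 21, and lactone placement no longer depends on an alkoxide equilibrium.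

2. Step 8. The dithiane anion may act as a base (γ-deprotonation of the butenolide) or add 1,2, and the hindered aldol may revert before the quench. Fallback, setting out from 11 and 8: the conjugate addition is run alone and quenched cold to isolate the trans Michael adduct lactone F1. Its enolate is then regenerated separately (LDA, THF, −78 °C), transmetalated with ZnCl2 and treated with 12, so that the aldol is optimised on its own. The route is rejoined at 15.

3. Step 15. Hydrogenolysis may run on into the benzylic C7–O ether or the C7′–O lactone bond. Fallback, setting out from 23: non-reductive debenzylation with BCl3 and pentamethylbenzene as cation scavenger (CH2Cl2, −78 °C) cleaves only the aryl benzyl ethers and arrives directly at 24; no compound outside the list is formed (F0).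

**Further compounds**

F1 | step 8 | (4R,5R)-4-[2-(4-benzyloxy-3,5-dimethoxyphenyl)-1,3-dithian-2-yl]-5-[(tert-butyldiphenylsilyloxy)methyl]dihydrofuran-2(3H)-one | O=C1C[C@@H](C2(c3cc(OC)c(OCc4ccccc4)c(OC)c3)SCCCS2)[C@H](CO[Si](c2ccccc2)(c2ccccc2)C(C)(C)C)O1
F2 | step 10 | (3S,4S,5R)-4-[(S)-(4-benzyloxy-3,5-dimethoxyphenyl)(hydroxy)methyl]-3-[(4-benzyloxy-3-methoxyphenyl)(hydroxy)methyl]-5-[(tert-butyldiphenylsilyloxy)methyl]dihydrofuran-2(3H)-one | O=C1O[C@@H](CO[Si](c2ccccc2)(c2ccccc2)C(C)(C)C)[C@H]([C@H](O)c2cc(OC)c(OCc3ccccc3)c(OC)c2)[C@H]1C(O)c1ccc(OCc2ccccc2)c(OC)c1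
F3 | step 10 | (3S,4S,5R)-4-[(S)-(4-benzyloxy-3,5-dimethoxyphenyl)(hydroxy)methyl]-3-[(4-benzyloxy-3-methoxyphenyl)(hydroxy)methyl]-5-(hydroxymethyl)dihydrofuran-2(3H)-one | O=C1O[C@@H](CO)[C@H]([C@H](O)c2cc(OC)c(OCc3ccccc3)c(OC)c2)[C@H]1C(O)c1ccc(OCc2ccccc2)c(OC)c1
F4 | step 10 | lithium carboxylate from lactone opening of F3 (tetrahydroxy acid salt, stereocentres as in F3) | [Li+].[O-]C(=O)[C@H](C(O)c1ccc(OCc2ccccc2)c(OC)c1)[C@@H]([C@H](O)c1cc(OC)c(OCc2ccccc2)c(OC)c1)[C@@H](O)CO
F0 | step 15 | none | none
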